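## Structural features

The target is a single cyclohexene. Its atoms are labelled here C1 (quaternary carbon with two methyl groups), C2 (CHCl), C3 (CH2), C4 (=CH), C5 (substituted alkene carbon) and C6 (CHBr) in the ring, with a side chain C7 (CHCl) and C8 (CH2Br) on C5. There are three stereocentres, C2 (R), C6 (S) and C7 (S): C2 and C6 both sit on the quaternary C1 with their halogens trans, and C6 and C7 both sit on the alkene carbon C5, one inside and one outside the ring. The molecule has no oxygen or carbonyl handle, so all four carbon–halogen bonds must be traced to precursor functions. The allylic bromide at C6 and the allylic chloride at C7 are fragile (ionisation, allylic transposition, 1,4-elimination), and the vicinal C7/C8 halide pair invites halogen participation. The real difficulty is that C2 and C6 are both neopentyl-type: C2 is unactivated, so its chloride cannot reasonably come from substitution, and C6 can be substituted only because it is allylic. In addition the stereocentres relay poorly, because C1 insulates C2 and C7 is exocyclic. The key step exploits the C4=C5 alkene flanked by the allylic carbons C6 and C7: opened there, the frame is an acyclic 2-methylene-1,3-dioxygenated unit (C6–C5(=CH2)–C7) joined through C1 to a C2 that carries an allyl group, a 1,7-diene whose gem-dimethyl group favours closure.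

## Logic of the disconnections

20 to 19: the C6–Br and C8–Br bonds are cut together. The allylic bromide is the most labile function and should exist only in the final compound. Both bromines come from hydroxyls, C8 by direct displacement and C6 with inversion, so 19 must carry its C6 oxygen cis to the C2 chlorine. The forward step must invert a hindered allylic centre without transposition.

19 to 18 to 17: the C7–Cl bond is cut and traced to a C7 hydroxyl of opposite configuration in 17. The oxygens at C6 and C8 carry the same silyl group in 18, so one deprotection gives 19. The forward step is a substitution with inversion at a secondary allylic carbon that has no participating neighbour.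

17 to 16 to 15: no skeletal bond is cut. The C7/C8 diol is differentiated by silylating the primary hydroxyl, and the diol is traced to a cyclic acetal so that both oxygens and the C7 configuration come from 1. The demand is that acetal hydrolysis spares the C6 silyl ether.

15 to 14: the C4=C5 double bond is cut, opening the ring to a triene with a terminal alkene at C4 and a 1,1-disubstituted alkene at C5. Ring closure then becomes a stereochemically silent event, and all three stereocentres move into an open chain where each can be set by its own reagent. The demand is ring closure at a shielded 1,1-disubstituted alkene in preference to intermolecular reaction.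

14 to 11 and 12 (through 13): the C3–C4 single bond is cut, so the allyl terminus arrives as the vinyl nucleophile 12 on a C3 electrophile. This leaves the C2 chloride next to a primary alcohol, the signature of a reduced α-chloro aldehyde. The demand is that substitution at C3 outruns any elimination involving the vicinal chloride.

11 to 9 (through 10): the C2–Cl bond is cut. Electrophilic chlorination of the enamine of 9 puts chlorine on the neopentyl C2 without any substitution there, and reduction secures the labile product. The demand is catalyst control over C2 in a substrate that already holds C6 and C7.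

9 to 7 (through 8): the C3 aldehyde is traced to a terminal alkene with one extra carbon. The whole C6–C1–C2–C3 unit can then come from 5 with no protecting group at C3. The demand is cleavage of the monosubstituted alkene in the presence of the hindered 1,1-disubstituted one.

7 to 6 to 4 and 5: after removing the silyl ether, the C5–C6 bond is cut into an alkenyl nucleophile derived from 4 and the achiral aldehyde 5. This is the most convergent cut. Because 5 is achiral and C7 is a weak controller, C6 must be set by a chiral ligand on the metal.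

4 to 3 to 2 to 1: functional-group changes only. The enol triflate comes from the methyl ketone, and the ketone from 1 plus a methyl nucleophile; that methyl carbon is the methylene later expelled in the ring closure. The demand is that C7, α to a carbonyl in 3, is never deprotonated.

## Other disconnections considered

Alternative 1: The cut removes C2–C3 and C1–C6, so the ring is assembled from diene A1 (C3 to C6, bromine on C5, silyloxy on C6) and dienophile A2 (C1 and C2, chlorine on C2, a formyl group on C1 standing in for the second methyl). The forward key step is a [4+2] cycloaddition under a chiral oxazaborolidinium Lewis acid to give adduct A3.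
- In its favour: one step makes the ring, the quaternary carbon and the C2 chlorine, and it fixes chlorine and the C6 oxygen cis through dienophile geometry and the endo rule. On relative control of C2/C6 and on convergence of ring construction it is better than the chosen plan, which needs a ligand-controlled addition for C6. The vinyl bromide of A3 is a good handle for attaching C7 and C8.
- Against it: A2 is a β-chloro, α-branched enal that is hindered, deactivated and able to lose its geometry on the Lewis acid, and the bromine lowers the reactivity of A1. The formyl group of A3 must then be reduced to methyl at a neopentyl carbon next to a chloride and an allylic silyl ether, where basic hydrazone methods invite loss of HCl. C7 must be created later by a separate reagent-controlled step, whereas the chosen plan takes it from the chiral pool.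
- Comparison: mechanistically it is a stereospecific pericyclic step against a metathesis with no stereochemical content. In step economy it is shorter up to the ring and longer after it, so roughly equal overall.

Alternative 2: The cut is C5–C6 with the alkene kept, giving the acyclic enone aldehyde A6. A nucleophilic phosphine adds to C4, the enolate carbon C5 attacks the aldehyde C6, and loss of the phosphine gives hydroxy enone A7. A6 would come from (R)-pantolactone A4 through the chloro lactone A5 formed with inversion.
- In its favour: C2 comes from a cheap chiral-pool lactone with no asymmetric catalysis, which is better than the chosen plan on that point. The ring closure is metal-free and gives the C6 hydroxyl free, next to a ring enone that would allow ring-based correction of C6.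
- Against it: the chloride must be introduced on A4 by substitution at a neopentyl carbon, and A5 has an enolisable α-hydrogen at the new stereocentre. C3 must be taken from the carboxyl level to a methylene and joined to C4 next to the chloride, the same bond problem as step 8 here, so equal in difficulty but with extra redox steps. The cyclisation sets C6 only under substrate control and is reversible, and A6 can lose HCl by vinylogous enolisation. After ring closure the acetyl group of A7 needs oxygenation at C8 and stereoselective reduction at C7 before the same halogenations, which is longer than the five steps that follow the chosen key step.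
- Comparison: both plans fix C2 before the ring forms and leave C6 and C7 as alcohols for late inversion; on that they are equal.

Alternative 3: The cut removes both chlorines and reconnects C2 to C4, leading back to the bicyclic alkene A8, a bicyclo[3.1.0]hexane with an exocyclic C5=C7 alkene. An ammonium trichloride delivers electrophilic chlorine to C7, and chloride opens the cyclopropylcarbinyl cation at C2 with inversion to give dichloride A9.
- A9 is identical with 18, so from there the two plans share the last two steps and are equal.
- In its favour: two C–Cl bonds, the ring enlargement and the C4=C5 alkene arise in one operation. In halogen economy it is better than the chosen plan, which needs steps 7 and 12 and the protecting-group steps 10 and 11.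
- Against it: A8 carries three ring stereocentres and an alkene of defined geometry, so the difficulty moves into its synthesis, which is unlikely to be shorter than the route to 14. The configurations at C2 and C7 depend on a concerted anti 1,5-addition. A cation with a lifetime could be captured at C5, rearrange, or lose the C2 configuration.
- Comparison: a cationic, stereochemically demanding key step against a neutral, stereochemically silent one. The chosen plan spreads its risk over several individually precedented steps.

Key step: step 9

Assumption: the sense of induction written for the amine of step 7 and the sulfonamide ligand of step 4 follows the usual steric models; if either proves opposite, the enantiomeric catalyst or ligand is used and nothing else changes.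

Remark: TBS is tert-butyldimethylsilyl and atom labels C1 to C8 are those of the target. Some descriptors change through priority alone, with no change at the centre: the dioxolane carbon in step 4, C6 in steps 7 and 12, and C2 in step 8.

## Route

Step 1
Reactants: 1 (4S)-2,2-dimethyl-1,3-dioxolane-4-carbaldehyde
Product: 2 1-[(4S)-2,2-dimethyl-1,3-dioxolan-4-yl]ethan-1-ol (both carbinol epimers)
Conditions: MeMgBr, THF, −78 → 0 °C; aq. NH4Cl
Reagents that add atoms: methylmagnesium bromide, C[Mg]Br
Why: Grignard addition to the aldehyde; the new carbinol centre is destroyed in step 2, so its configuration does not matter, and C7 is not enolised at low temperature.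

Step 2
Reactants: 2 1-[(4S)-2,2-dimethyl-1,3-dioxolan-4-yl]ethan-1-ol
Product: 3 1-[(4S)-2,2-dimethyl-1,3-dioxolan-4-yl]ethan-1-one
Conditions: Dess–Martin periodinane, NaHCO3, CH2Cl2, 0 °C → rt
Reagents that add atoms: none
Why: Dess–Martin oxidation of a secondary alcohol under buffered, non-basic conditions, chosen so that the α-alkoxy ketone is not epimerised at C7.

Step 3
Reactants: 3 1-[(4S)-2,2-dimethyl-1,3-dioxolan-4-yl]ethan-1-one
Product: 4 1-[(4S)-2,2-dimethyl-1,3-dioxolan-4-yl]ethenyl trifluoromethanesulfonate
Conditions: KN(SiMe3)2, THF, −78 °C; then PhNTf2, −78 → 0 °C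
Reagents that add atoms: N-phenylbis(trifluoromethanesulfonimide), O=S(=O)(N(c1ccccc1)S(=O)(=O)C(F)(F)F)C(F)(F)F
Why: Kinetic enolisation with a bulky amide removes a methyl proton and not the hindered α-alkoxy methine, and O-sulfonylation of that enolate gives the 1,1-disubstituted enol triflate; C7 stays untouched because its proton is never removed.

Step 4
Reactants: 4 1-[(4S)-2,2-dimethyl-1,3-dioxolan-4-yl]ethenyl trifluoromethanesulfonate; 5 2,2-dimethylpent-4-enal
Product: 6 (3R)-2-[(4R)-2,2-dimethyl-1,3-dioxolan-4-yl]-4,4-dimethylhepta-1,6-dien-3-ol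
Conditions: CrCl2 (3 equiv), (S)-N-[2-(4-isopropyl-4,5-dihydro-1,3-oxazol-2-yl)-6-methylphenyl]methanesulfonamide (3.3 equiv), Et3N (3.3 equiv), NiCl2 (5 mol%), THF, rt
Reagents that add atoms: none
Why: Asymmetric Nozaki–Hiyama–Kishi reaction: zerovalent nickel inserts into the C–O bond of the enol triflate, the alkenyl group passes to trivalent chromium, and the alkenylchromium adds to the aldehyde to form C5–C6. The aldehyde is achiral and C7 biases the addition only weakly, so the new C6 centre is set by the chiral sulfonamide bound to chromium (reagent control). The acetonide and the terminal alkene are inert to the chromium reagent.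

Step 5
Reactants: 6 (3R)-2-[(4R)-2,2-dimethyl-1,3-dioxolan-4-yl]-4,4-dimethylhepta-1,6-dien-3-ol
Product: 7 TBS ether of 6, tert-butyl{[(3R)-2-[(4R)-2,2-dimethyl-1,3-dioxolan-4-yl]-4,4-dimethylhepta-1,6-dien-3-yl]oxy}dimethylsilane
Conditions: TBSOTf, 2,6-lutidine, CH2Cl2, −78 → 0 °C
Reagents that add atoms: tert-butyldimethylsilyl trifluoromethanesulfonate, CC(C)(C)[Si](C)(C)OS(=O)(=O)C(F)(F)F
Why: Silylation of a hindered secondary alcohol with the silyl triflate, buffered so that the acetonide survives; this ether later matches the one placed on C8, so both can be removed together.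

Step 6
Reactants: 7 tert-butyl{[(3R)-2-[(4R)-2,2-dimethyl-1,3-dioxolan-4-yl]-4,4-dimethylhepta-1,6-dien-3-yl]oxy}dimethylsilane
Product: 9 (4R)-4-[(TBS)oxy]-5-[(4R)-2,2-dimethyl-1,3-dioxolan-4-yl]-3,3-dimethylhex-5-enal, via vicinal diol 8 (not isolated)
Conditions: OsO4 (2 mol%), NaIO4 (4 equiv), 2,6-lutidine, dioxane/H2O 3:1, rt
Reagents that add atoms: osmium tetroxide, O=[Os](=O)(=O)=O (oxygen carrier, reoxidised by sodium periodate, [Na+].[O-]I(=O)(=O)=O)
Why: Lemieux–Johnson cleavage: osmylation is expected at the unhindered monosubstituted alkene, because the 1,1-disubstituted alkene lies between two oxygen-bearing, fully substituted carbons that shield it and withdraw electron density. Periodate cleaves diol 8 in the flask, and lutidine suppresses acetonide loss and over-oxidation.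

Step 7
Reactants: 9 (4R)-4-[(TBS)oxy]-5-[(4R)-2,2-dimethyl-1,3-dioxolan-4-yl]-3,3-dimethylhex-5-enal
Product: 11 (2S,4S)-4-[(TBS)oxy]-2-chloro-5-[(4R)-2,2-dimethyl-1,3-dioxolan-4-yl]-3,3-dimethylhex-5-en-1-ol, via α-chloro aldehyde 10 (not isolated)
Conditions: (2R,5R)-2,5-diphenylpyrrolidine (10 mol%), N-chlorosuccinimide (1.3 equiv), CH2Cl2, rt; then NaBH4, MeOH, 0 °C
Reagents that add atoms: N-chlorosuccinimide, O=C1CCC(=O)N1Cl
Why: Enamine-catalysed α-chlorination: the C2-symmetric amine forms the E-enamine of 9 and blocks one face, so chlorine enters C2 from the other; the catalyst, not the distant C6 centre, sets C2. Immediate borohydride reduction fixes the configurationally labile α-chloro aldehyde 10 as the chlorohydrin.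

Step 8
Reactants: 11 (2S,4S)-4-[(TBS)oxy]-2-chloro-5-[(4R)-2,2-dimethyl-1,3-dioxolan-4-yl]-3,3-dimethylhex-5-en-1-ol; 12 vinylmagnesium bromide
Product: 14 tert-butyl{[(3S,5R)-5-chloro-2-[(4R)-2,2-dimethyl-1,3-dioxolan-4-yl]-4,4-dimethylocta-1,7-dien-3-yl]oxy}dimethylsilane, via primary triflate 13 (not isolated)
Conditions: Tf2O, 2,6-lutidine, CH2Cl2, −78 °C; then CH2=CHMgBr (3 equiv), CuI (10 mol%), THF/Et2O, −78 → −20 °C
Reagents that add atoms: trifluoromethanesulfonic anhydride, O=S(=O)(OS(=O)(=O)C(F)(F)F)C(F)(F)F (its atoms stay in 13 only; the vinyl group comes from reactant 12)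
Why: Copper-catalysed coupling of a Grignard reagent with a primary alkyl triflate: the vinylcuprate displaces triflate at C3 by SN2 and reductive elimination forms C3–C4. The secondary chloride at C2 is flanked by the quaternary carbon and is not displaced, and the low temperature is meant to outrun loss of chloride from the organocopper intermediate.

Step 9
Reactants: 14 tert-butyl{[(3S,5R)-5-chloro-2-[(4R)-2,2-dimethyl-1,3-dioxolan-4-yl]-4,4-dimethylocta-1,7-dien-3-yl]oxy}dimethylsilane
Product: 15 tert-butyl{[(1S,5R)-5-chloro-2-[(4R)-2,2-dimethyl-1,3-dioxolan-4-yl]-6,6-dimethylcyclohex-2-en-1-yl]oxy}dimethylsilane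
Conditions: second-generation Grubbs catalyst (H2IMes)(PCy3)Cl2Ru=CHPh (5 mol%), CH2Cl2 (0.005 M), 40 °C
Reagents that add atoms: none
Why: Alkene metathesis by the cycloaddition/cycloreversion sequence: the ruthenium benzylidene exchanges first with the unhindered allyl terminus and so places the alkylidene on C4, this alkylidene adds intramolecularly across C5=CH2 to a ruthenacyclobutane, and cycloreversion forms C4=C5 and a ruthenium methylidene whose CH2 leaves as ethylene. The closest known reaction type is ring-closing metathesis of a monosubstituted with a 1,1-disubstituted alkene to a trisubstituted cyclohexene, for which this catalyst is the usual choice. The ring closes as a six-membered carbocycle from a 1,7-diene, the tether C3–C2–C1–C6 supplying four ring atoms and the alkene carbons C4 and C5 the other two. No stereocentre is formed, and C2, C6 and C7 cannot epimerise because none of them carries an acidic or metal-bound hydrogen during the cycle. The step needs cyclisation in preference to intermolecular metathesis of the allyl group, which high dilution and the gem-dimethyl group at C1 (it folds the chain) secure. It needs the catalyst to load at the right alkene, which the substrate secures because the 1,1-disubstituted alkene is shielded by the silyl ether and the dioxolane and reacts only once the alkylidene is held next to it. The secondary chloride, the silyl ether and the acetonide are inert to the ruthenium carbene, and loss of ethylene makes the closure irreversible.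

Step 10
Reactants: 15 tert-butyl{[(1S,5R)-5-chloro-2-[(4R)-2,2-dimethyl-1,3-dioxolan-4-yl]-6,6-dimethylcyclohex-2-en-1-yl]oxy}dimethylsilane
Product: 16 (1R)-1-[(4R,6S)-6-[(TBS)oxy]-4-chloro-5,5-dimethylcyclohex-1-en-1-yl]ethane-1,2-diol
Conditions: AcOH/H2O/THF 3:1:1, 40 °C
Reagents that add atoms: none
Why: Acid-catalysed acetal hydrolysis; the terminal acetonide is cleaved much faster than the secondary silyl ether next to the quaternary carbon, and the acid is too weak to ionise the allylic C–O bonds.

Step 11
Reactants: 16 (1R)-1-[(4R,6S)-6-[(TBS)oxy]-4-chloro-5,5-dimethylcyclohex-1-en-1-yl]ethane-1,2-diol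
Product: 17 (1R)-2-[(TBS)oxy]-1-[(4R,6S)-6-[(TBS)oxy]-4-chloro-5,5-dimethylcyclohex-1-en-1-yl]ethan-1-ol
Conditions: TBSCl (1.05 equiv), imidazole, CH2Cl2, −20 → 0 °C
Reagents that add atoms: tert-butyldimethylsilyl chloride, CC(C)(C)[Si](C)(C)Cl
Why: Sterically selective silylation of the primary hydroxyl of a 1,2-diol; only the C7 hydroxyl stays free, and a silyl ether at C8 cannot take part as a neighbouring group in the next step.

Step 12
Reactants: 17 (1R)-2-[(TBS)oxy]-1-[(4R,6S)-6-[(TBS)oxy]-4-chloro-5,5-dimethylcyclohex-1-en-1-yl]ethan-1-ol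
Product: 18 tert-butyl{(2S)-2-[(4R,6R)-6-[(TBS)oxy]-4-chloro-5,5-dimethylcyclohex-1-en-1-yl]-2-chloroethoxy}dimethylsilane
Conditions: PPh3, hexachloroacetone, CH2Cl2, −20 → 0 °C
Reagents that add atoms: hexachloroacetone, O=C(C(Cl)(Cl)Cl)C(Cl)(Cl)Cl
Why: Appel-type chlorination of an allylic alcohol with triphenylphosphine and hexachloroacetone: chloride displaces the oxyphosphonium group at C7 by SN2 with inversion, which converts the configuration inherited from 1 into that of the target. Direct attack is favoured over allylic transposition because the other allyl terminus, C4, is a ring carbon of a trisubstituted alkene.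

Step 13
Reactants: 18 tert-butyl{(2S)-2-[(4R,6R)-6-[(TBS)oxy]-4-chloro-5,5-dimethylcyclohex-1-en-1-yl]-2-chloroethoxy}dimethylsilane
Product: 19 (1R,5R)-5-chloro-2-[(1S)-1-chloro-2-hydroxyethyl]-6,6-dimethylcyclohex-2-en-1-ol
Conditions: HF (48% aq.), MeCN, 0 °C → rt
Reagents that add atoms: none
Why: Acidic fluoride cleaves both silyl ethers; acid is used and not Bu4NF because an alkoxide at C8 would displace the C7 chloride and close an epoxide.

Step 14
Reactants: 19 (1R,5R)-5-chloro-2-[(1S)-1-chloro-2-hydroxyethyl]-6,6-dimethylcyclohex-2-en-1-ol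
Product: 20 (4R,6S)-6-bromo-1-[(1S)-2-bromo-1-chloroethyl]-4-chloro-5,5-dimethylcyclohex-1-ene
Conditions: CBr4 (3 equiv), PPh3 (3 equiv), CH2Cl2, 0 °C → rt
Reagents that add atoms: carbon tetrabromide, BrC(Br)(Br)Br
Why: Double Appel bromination: bromide displaces the primary oxyphosphonium group at C8 directly and the allylic one at C6 with inversion, which turns the alcohol cis to the C2 chlorine into the trans bromide of the target. Even if the hindered C6 centre reacts through a tight ion pair, bromide is expected on the same face, because attack anti to the leaving group is also the favoured axial attack on the half-chair with the C2 chlorine equatorial.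

## Compound list

1 | (4S)-2,2-dimethyl-1,3-dioxolane-4-carbaldehyde, (S)-glyceraldehyde acetonide | O=C[C@@H]1COC(C)(C)O1 | starting material
2 | 1-[(4S)-2,2-dimethyl-1,3-dioxolan-4-yl]ethan-1-ol, both carbinol epimers | CC(O)[C@@H]1COC(C)(C)O1 | intermediate
3 | 1-[(4S)-2,2-dimethyl-1,3-dioxolan-4-yl]ethan-1-one | CC(=O)[C@@H]1COC(C)(C)O1 | intermediate
4 | 1-[(4S)-2,2-dimethyl-1,3-dioxolan-4-yl]ethenyl trifluoromethanesulfonate | C=C(OS(=O)(=O)C(F)(F)F)[C@@H]1COC(C)(C)O1 | intermediate
5 | 2,2-dimethylpent-4-enal | C=CCC(C)(C)C=O | starting material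
6 | (3R)-2-[(4R)-2,2-dimethyl-1,3-dioxolan-4-yl]-4,4-dimethylhepta-1,6-dien-3-ol | C=CCC(C)(C)[C@@H](O)C(=C)[C@@H]1COC(C)(C)O1 | intermediate
7 | tert-butyl{[(3R)-2-[(4R)-2,2-dimethyl-1,3-dioxolan-4-yl]-4,4-dimethylhepta-1,6-dien-3-yl]oxy}dimethylsilane | C=CCC(C)(C)[C@@H](O[Si](C)(C)C(C)(C)C)C(=C)[C@@H]1COC(C)(C)O1 | intermediate
8 | (5R)-5-[(tert-butyldimethylsilyl)oxy]-6-[(4R)-2,2-dimethyl-1,3-dioxolan-4-yl]-4,4-dimethylhept-6-ene-1,2-diol, both C2 epimers | OCC(O)CC(C)(C)[C@@H](O[Si](C)(C)C(C)(C)C)C(=C)[C@@H]1COC(C)(C)O1 | intermediate (not isolated)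
9 | (4R)-4-[(tert-butyldimethylsilyl)oxy]-5-[(4R)-2,2-dimethyl-1,3-dioxolan-4-yl]-3,3-dimethylhex-5-enal | O=CCC(C)(C)[C@@H](O[Si](C)(C)C(C)(C)C)C(=C)[C@@H]1COC(C)(C)O1 | intermediate
10 | (2S,4S)-4-[(tert-butyldimethylsilyl)oxy]-2-chloro-5-[(4R)-2,2-dimethyl-1,3-dioxolan-4-yl]-3,3-dimethylhex-5-enal | O=C[C@@H](Cl)C(C)(C)[C@@H](O[Si](C)(C)C(C)(C)C)C(=C)[C@@H]1COC(C)(C)O1 | intermediate (not isolated)
11 | (2S,4S)-4-[(tert-butyldimethylsilyl)oxy]-2-chloro-5-[(4R)-2,2-dimethyl-1,3-dioxolan-4-yl]-3,3-dimethylhex-5-en-1-ol | OC[C@@H](Cl)C(C)(C)[C@@H](O[Si](C)(C)C(C)(C)C)C(=C)[C@@H]1COC(C)(C)O1 | intermediate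
12 | vinylmagnesium bromide | C=C[Mg]Br | starting material
13 | (2S,4S)-4-[(tert-butyldimethylsilyl)oxy]-2-chloro-5-[(4R)-2,2-dimethyl-1,3-dioxolan-4-yl]-3,3-dimethylhex-5-en-1-yl trifluoromethanesulfonate | O=S(=O)(OC[C@@H](Cl)C(C)(C)[C@@H](O[Si](C)(C)C(C)(C)C)C(=C)[C@@H]1COC(C)(C)O1)C(F)(F)F | intermediate (not isolated)
14 | tert-butyl{[(3S,5R)-5-chloro-2-[(4R)-2,2-dimethyl-1,3-dioxolan-4-yl]-4,4-dimethylocta-1,7-dien-3-yl]oxy}dimethylsilane | C=CC[C@@H](Cl)C(C)(C)[C@@H](O[Si](C)(C)C(C)(C)C)C(=C)[C@@H]1COC(C)(C)O1 | intermediate
15 | tert-butyl{[(1S,5R)-5-chloro-2-[(4R)-2,2-dimethyl-1,3-dioxolan-4-yl]-6,6-dimethylcyclohex-2-en-1-yl]oxy}dimethylsilane | CC1(C)[C@H](Cl)CC=C([C@@H]2COC(C)(C)O2)[C@@H]1O[Si](C)(C)C(C)(C)C | intermediate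
16 | (1R)-1-[(4R,6S)-6-[(tert-butyldimethylsilyl)oxy]-4-chloro-5,5-dimethylcyclohex-1-en-1-yl]ethane-1,2-diol | CC1(C)[C@H](Cl)CC=C([C@@H](O)CO)[C@@H]1O[Si](C)(C)C(C)(C)C | intermediate
17 | (1R)-2-[(tert-butyldimethylsilyl)oxy]-1-[(4R,6S)-6-[(tert-butyldimethylsilyl)oxy]-4-chloro-5,5-dimethylcyclohex-1-en-1-yl]ethan-1-ol | CC1(C)[C@H](Cl)CC=C([C@@H](O)CO[Si](C)(C)C(C)(C)C)[C@@H]1O[Si](C)(C)C(C)(C)C | intermediate
18 | tert-butyl{(2S)-2-[(4R,6R)-6-[(tert-butyldimethylsilyl)oxy]-4-chloro-5,5-dimethylcyclohex-1-en-1-yl]-2-chloroethoxy}dimethylsilane | CC1(C)[C@H](Cl)CC=C([C@H](Cl)CO[Si](C)(C)C(C)(C)C)[C@@H]1O[Si](C)(C)C(C)(C)C | intermediate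
19 | (1R,5R)-5-chloro-2-[(1S)-1-chloro-2-hydroxyethyl]-6,6-dimethylcyclohex-2-en-1-ol | CC1(C)[C@H](Cl)CC=C([C@H](Cl)CO)[C@@H]1O | intermediate
20 | (4R,6S)-6-bromo-1-[(1S)-2-bromo-1-chloroethyl]-4-chloro-5,5-dimethylcyclohex-1-ene | CC1(C)[C@H](Cl)CC=C([C@H](Cl)CBr)[C@H]1Br | target

## Step count and least certain steps

Total step count: 14. Longest linear sequence: 14 steps (1 to 20); 5 and 12 enter as purchased materials.

Step 9 (key step). The ruthenium alkylidene at C4 may fail to engage the shielded 1,1-disubstituted alkene, so that intermolecular metathesis of the allyl terminus or alkene migration takes over. Fallback: close the ring on a less encumbered, hydroxyl-bearing substrate. Setting out from 14, the silyl ether is removed (Bu4NF, THF, 0 °C) to give the free allylic alcohol (3S,5R)-5-chloro-2-[(4R)-2,2-dimethyl-1,3-dioxolan-4-yl]-4,4-dimethylocta-1,7-dien-3-ol F1. Ring-closing metathesis of F1 under the conditions of step 9 gives the cyclohexenol F2, and silylation (TBSOTf, 2,6-lutidine) returns to the route at 15.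

Step 4. Addition of the alkenylchromium to the neopentyl aldehyde may be slow, so that ligand-free background addition or protonation of the organometallic erodes the facial selectivity or the conversion. Fallback: replace catalyst control by separation and recycling. Setting out from 6 obtained together with its C6 epimer F3, the two are separated by chromatography. F3 is oxidised (Dess–Martin periodinane) to the enone 2-[(4R)-2,2-dimethyl-1,3-dioxolan-4-yl]-4,4-dimethylhepta-1,6-dien-3-one F4. F4 is reduced (NaBH4, CeCl3·7H2O, MeOH, −78 °C) to a fresh mixture that re-enters the separation, and the route is rejoined at 6.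

Step 6. Osmylation may also take place at the 1,1-disubstituted alkene, since osmium tetroxide intrinsically prefers the more substituted double bond and the steric and inductive handicap may not suffice. Fallback: move the oxidative cleavage to a stage where only one alkene exists. The sequence sets out from 4 and returns at 11.
- Commercial 3,3-dimethylpent-4-enal F5 is chlorinated and reduced as in step 7 to (2S)-2-chloro-3,3-dimethylpent-4-en-1-ol F6.
- F6 is silylated (TBSCl, imidazole) to the silyl ether F7 and ozonised (O3, CH2Cl2, −78 °C; PPh3) to the aldehyde F8.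
- Coupling of F8 with 4 under the conditions of step 4 gives the allylic alcohol F9, and silylation (TBSOTf, 2,6-lutidine) gives the bis-silyl ether F10.
- Selective cleavage of the primary silyl ether (HF·pyridine, pyridine, THF, 0 °C) gives 11.

Step 8. The organocopper intermediate may expel the vicinal chloride, or the triflate may undergo base-induced elimination or be attacked by the silyl ether oxygen, each consuming 13 without forming C3–C4. Fallback: an sp-carbon nucleophile and a semi-reduction in place of organocopper chemistry. Setting out from 13 (made from 11 as in step 8), displacement with LiC≡CSiMe3 (THF/DMPU, −78 → −20 °C) gives the silylalkyne F11, and K2CO3 in MeOH gives the terminal alkyne F12. Semi-hydrogenation (H2, Pd on CaCO3 poisoned with Pb(OAc)2, quinoline) returns to the route at 14.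

Step 12. The activated C7 alcohol may react with allylic transposition to C4 or through an ion pair with partial retention, or may eliminate to a diene. Fallback: deliver chloride by opening an epoxide. Setting out from 16, selective sulfonylation of the primary hydroxyl (TsCl, Et3N, Bu2SnO cat.) gives the primary tosylate F13, and K2CO3 in MeOH closes the epoxide F14 with C7 unchanged. HCl in Et2O at −78 °C opens F14 at the allylic carbon with inversion to the chlorohydrin F15, and desilylation as in step 13 returns to the route at 19.

Step 14. At the neopentyl allylic C6 the oxyphosphonium intermediate may stall, ionise with loss of stereochemical integrity, or react with allylic transposition, while the primary position reacts normally. Fallback: separate the two substitutions and use sulfonate displacement at C6. Setting out from 19, limited reagent (CBr4 1.1 equiv, PPh3, CH2Cl2, −40 °C) brominates only C8 to give the bromo alcohol F16. Methanesulfonic anhydride and pyridine give the methanesulfonate F17, and LiBr in THF displaces it with inversion to reach 20.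

## Further compounds

F1 | step 9 | (3S,5R)-5-chloro-2-[(4R)-2,2-dimethyl-1,3-dioxolan-4-yl]-4,4-dimethylocta-1,7-dien-3-ol | C=CC[C@@H](Cl)C(C)(C)[C@@H](O)C(=C)[C@@H]1COC(C)(C)O1
F2 | step 9 | (1S,5R)-5-chloro-2-[(4R)-2,2-dimethyl-1,3-dioxolan-4-yl]-6,6-dimethylcyclohex-2-en-1-ol | CC1(C)[C@H](Cl)CC=C([C@@H]2COC(C)(C)O2)[C@@H]1O
F3 | step 4 | (3S)-2-[(4R)-2,2-dimethyl-1,3-dioxolan-4-yl]-4,4-dimethylhepta-1,6-dien-3-ol | C=CCC(C)(C)[C@H](O)C(=C)[C@@H]1COC(C)(C)O1
F4 | step 4 | 2-[(4R)-2,2-dimethyl-1,3-dioxolan-4-yl]-4,4-dimethylhepta-1,6-dien-3-one | C=CCC(C)(C)C(=O)C(=C)[C@@H]1COC(C)(C)O1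
F5 | step 6 | 3,3-dimethylpent-4-enal | C=CC(C)(C)CC=O
F6 | step 6 | (2S)-2-chloro-3,3-dimethylpent-4-en-1-ol | OC[C@@H](Cl)C(C)(C)C=C
F7 | step 6 | tert-butyl{[(2S)-2-chloro-3,3-dimethylpent-4-en-1-yl]oxy}dimethylsilane | CC(C)(C)[Si](C)(C)OC[C@@H](Cl)C(C)(C)C=C
F8 | step 6 | (3S)-4-[(tert-butyldimethylsilyl)oxy]-3-chloro-2,2-dimethylbutanal | CC(C)(C)[Si](C)(C)OC[C@@H](Cl)C(C)(C)C=O
F9 | step 6 | (2S,4S)-1-[(tert-butyldimethylsilyl)oxy]-2-chloro-5-[(4R)-2,2-dimethyl-1,3-dioxolan-4-yl]-3,3-dimethylhex-5-en-4-ol | CC(C)(C)[Si](C)(C)OC[C@@H](Cl)C(C)(C)[C@@H](O)C(=C)[C@@H]1COC(C)(C)O1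
F10 | step 6 | bis(tert-butyldimethylsilyl) ether of (2S,4S)-2-chloro-5-[(4R)-2,2-dimethyl-1,3-dioxolan-4-yl]-3,3-dimethylhex-5-ene-1,4-diol | CC(C)(C)[Si](C)(C)OC[C@@H](Cl)C(C)(C)[C@@H](O[Si](C)(C)C(C)(C)C)C(=C)[C@@H]1COC(C)(C)O1
F11 | step 8 | tert-butyl{[(3S,5R)-5-chloro-2-[(4R)-2,2-dimethyl-1,3-dioxolan-4-yl]-4,4-dimethyl-8-(trimethylsilyl)oct-1-en-7-yn-3-yl]oxy}dimethylsilane | C[Si](C)(C)C#CC[C@@H](Cl)C(C)(C)[C@@H](O[Si](C)(C)C(C)(C)C)C(=C)[C@@H]1COC(C)(C)O1
F12 | step 8 | tert-butyl{[(3S,5R)-5-chloro-2-[(4R)-2,2-dimethyl-1,3-dioxolan-4-yl]-4,4-dimethyloct-1-en-7-yn-3-yl]oxy}dimethylsilane | C#CC[C@@H](Cl)C(C)(C)[C@@H](O[Si](C)(C)C(C)(C)C)C(=C)[C@@H]1COC(C)(C)O1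
F13 | step 12 | (2R)-2-[(4R,6S)-6-[(tert-butyldimethylsilyl)oxy]-4-chloro-5,5-dimethylcyclohex-1-en-1-yl]-2-hydroxyethyl 4-methylbenzenesulfonate | CC1(C)[C@H](Cl)CC=C([C@@H](O)COS(=O)(=O)c2ccc(C)cc2)[C@@H]1O[Si](C)(C)C(C)(C)C
F14 | step 12 | tert-butyl{[(1S,5R)-5-chloro-6,6-dimethyl-2-[(2R)-oxiran-2-yl]cyclohex-2-en-1-yl]oxy}dimethylsilane | CC1(C)[C@H](Cl)CC=C([C@@H]2CO2)[C@@H]1O[Si](C)(C)C(C)(C)C
F15 | step 12 | (2S)-2-[(4R,6R)-6-[(tert-butyldimethylsilyl)oxy]-4-chloro-5,5-dimethylcyclohex-1-en-1-yl]-2-chloroethan-1-ol | CC1(C)[C@H](Cl)CC=C([C@H](Cl)CO)[C@@H]1O[Si](C)(C)C(C)(C)C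
F16 | step 14 | (1R,5R)-2-[(1S)-2-bromo-1-chloroethyl]-5-chloro-6,6-dimethylcyclohex-2-en-1-ol | CC1(C)[C@H](Cl)CC=C([C@H](Cl)CBr)[C@@H]1O
F17 | step 14 | (1R,5R)-2-[(1S)-2-bromo-1-chloroethyl]-5-chloro-6,6-dimethylcyclohex-2-en-1-yl methanesulfonate | CC1(C)[C@H](Cl)CC=C([C@H](Cl)CBr)[C@@H]1OS(C)(=O)=O
A1 | alternative 1 | (1Z)-2-bromo-1-[(triisopropylsilyl)oxy]buta-1,3-diene | C=C/C(Br)=C/O[Si](C(C)C)(C(C)C)C(C)C
A2 | alternative 1 | (2Z)-3-chloro-2-methylprop-2-enal | Cl/C=C(/C)C=O
A3 | alternative 1 | 3-bromo-6-chloro-1-methyl-2-[(triisopropylsilyl)oxy]cyclohex-3-ene-1-carbaldehyde, formyl, chloro and silyloxy groups all cis | C[C@@]1(C=O)[C@H](Cl)CC=C(Br)[C@@H]1O[Si](C(C)C)(C(C)C)C(C)C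
A4 | alternative 2 | (R)-pantolactone, (3R)-3-hydroxy-4,4-dimethyloxolan-2-one | CC1(C)COC(=O)[C@@H]1O
A5 | alternative 2 | (3S)-3-chloro-4,4-dimethyloxolan-2-one | O=C1OCC(C)(C)[C@@H]1Cl
A6 | alternative 2 | (3R,5E)-3-chloro-2,2-dimethyl-7-oxooct-5-enal | CC(=O)/C=C/C[C@@H](Cl)C(C)(C)C=O
A7 | alternative 2 | 1-[(4R,6S)-4-chloro-6-hydroxy-5,5-dimethylcyclohex-1-en-1-yl]ethan-1-one | CC1(C)[C@H](Cl)CC=C(C(C)=O)[C@@H]1O
A8 | alternative 3 | (2Z)-3-[(tert-butyldimethylsilyl)oxy]-2-{2-[(tert-butyldimethylsilyl)oxy]ethylidene}-4,4-dimethylbicyclo[3.1.0]hexane, alkene geometry as an anti 1,5-addition would require | CC1(C)[C@@H]2C[C@@H]2/C(=C/CO[Si](C)(C)C(C)(C)C)[C@@H]1O[Si](C)(C)C(C)(C)C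
A9 | alternative 3 | bis(tert-butyldimethylsilyl) ether of (1R,5R)-5-chloro-2-[(1S)-1-chloro-2-hydroxyethyl]-6,6-dimethylcyclohex-2-en-1-ol, identical with 18 | CC1(C)[C@H](Cl)CC=C([C@H](Cl)CO[Si](C)(C)C(C)(C)C)[C@@H]1O[Si](C)(C)C(C)(C)C
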